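A leftover of 30.0% of the electrophile at 30 s is what this flask must show, and the charge of free base that gives it is what I seek.

electrophile 1.0 mM; protonated nucleophile 1.50 mM; time 30 s

    acid set free → by-product carried off (k1 = 0.657 s⁻¹)
    nucleophile + acid set free ⇌ protonated nucleophile, settled at all times (K2 = 1.4 × 10⁶ L mol⁻¹)
    electrophile + nucleophile → acid set free + target (k3 = 2190 L mol⁻¹ s⁻¹)
    acid set free + free base ⇌ salt of the base (K4 = 3.30 × 10⁷ L mol⁻¹, k4 = 7220 L mol⁻¹ s⁻¹)
    2 free base → self-condensation product (k5 = 174 L mol⁻¹ s⁻¹)

1. the concentration of free base at which the part of the electrophile that has reacted at 30 s is just 70%, in mM

- a step written with two of one species runs at k times the square of its concentration and takes two of it each time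
- the amount of free base is what is sought; it is there from the start
- run time (flask): 30 s

I write e for electrophile, n for nucleophile, h for acid set free and p for protonated nucleophile, and I take the fast balance as holding: n·h = p/K, with K its constant. With no base in the reckoning, n and h start equal, both 0.0327 mM, so p is the resting state of the nucleophile. Held at that n, the electrophile reaches 88.4% with no base. I distrust this, since each coupling of e with n uses up one n and sets one acid free, and both changes push n down.

A better estimate lets n return as acid leaves, and two acids must leave per coupling. So I set kL·h = 2kC·e·n, with kL the acid-loss constant and kC the coupling constant. The coupling then runs at κ√(e·p), where κ, the drain constant, is the root of kL·kC/(2K), 0.0227 s⁻¹. Each coupling takes one p net. Integrating gives 59.8% at 30 s without base, and 70% at 38.2 s, which leaves a lag of 8.25 s.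

One base removes one acid, half a coupling's worth, so covering that lag at once takes 0.417 mM. But capture isn't instantaneous: at the starting h the base has a half-life of 2.93 s, shorter than the run. I assume the drain stands still for 3 such half-lives, which lengthens the lag to 17.0 s. I commit to 0.781 mM.

The forecast says 0.9 mM, within 0.6 mM to 1.4 mM, more than my figure, on the ground that the base “disappears within seconds through self-condensation and acid capture”.

The simulation gives 0.947 mM, more than my 0.781 mM and inside the forecast's range. In this flask the free base has a half-life against acid capture of 2.0 s at 15.0 s, short against the run. At 30.0 s in this flask, loss of acid to by-product outruns capture, forward rate alone, 170 times over. Against the 59.8% reckoned without base, the 70% asked of this flask is a credit of 10 percentage points. A second flask, with half the protonated nucleophile and the same base charge, has 42.5% from κ without base, 52.5% with that same credit, and 51.7% in the simulation.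

The numbers of this flask are invented; the rest is arithmetic.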